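Which flask ends highest in over-reaction product, when substrate and reagent are charged equally and the flasks differ in how and how hot they go in?

| flask | substrate | reagent | capture agent | temperature | remark | time |
|---|---|---|---|---|---|---|
| summer | 0.42 M | 0.42 M | 0.42 M | 85 °C | run made earlier |  |
| noon | 0.42 M | 0.59 M | 0.42 M | 100 °C | run made earlier |  |
| dusk | 0.42 M | 0.92 M | 0.42 M | 85 °C | run made earlier |  |
| midnight | 0.42 M | 0.42 M | 0.84 M | 100 °C | run made earlier |  |
| theta | 0.42 M (fed, over 15 min) | 0.420 M | 0.420 M | 100 °C | all else is in the flask from the start; the feed brings no volume worth counting | 25 min |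
| beta | 0.42 M | 0.420 M | 0.420 M |  | everything together at the start at 70 °C, warmed to 100 °C at 15 min | 25 min |
| delta | 0.42 M | 0.420 M | 0.420 M | 100 °C | everything together at the start | 25 min |
| alpha | 0.42 M | 0.420 M (fed, over 15 min) | 0.420 M |  | the addition at 70 °C, then warmed to 100 °C; the feed brings no volume worth counting | 25 min |
| zeta | 0.42 M (in portions, 3, over 15 min) | 0.420 M | 0.420 M | 100 °C | first portion at the start, last at 15 min | 25 min |

- summer (time / min: over-reaction product / %, target / %): 3.00: 0.7, 3.1; 6.00: 1.4, 7.0; 12.0: 4.3, 15.8; 30.0: 12.1, 30.6
- noon (time / min: over-reaction product / %, target / %): 2.00: 4.6, 12.6; 5.00: 14.3, 26.7; 10.0: 28.8, 29.0; 25.0: 42.7, 24.5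
- dusk (time / min: over-reaction product / %, target / %): 12.0: 14.3, 16.9; 25.0: 36.5, 16.5; 40.0: 50.1, 9.4; 50.0: 55.2, 6.8
- midnight (time / min: over-reaction product / %, target / %): 3.00: 3.8, 15.5; 8.00: 11.2, 25.2; 15.0: 14.5, 25.1; 25.0: 16.6, 25.9

(scatter of a reading: 0.5 percentage points)

* the flask that comes out highest in amount of over-reaction product, in percent of the substrate charged, or "all alike" when all lie within 1.5 percentage points (theta / beta / delta / alpha / zeta / all alike)
* over-reaction product at the end, in percent of the substrate charged, theta
* over-reaction product at the end, in percent of the substrate charged, beta
* over-reaction product at the end, in percent of the substrate charged, delta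
* over-reaction product at the end, in percent of the substrate charged, alpha
* over-reaction product at the end, in percent of the substrate charged, zeta

- the analysis behind the earlier runs scatters by 0.5 percentage points, standard deviation

The reagent charged, in percent of the substrate charged, is 100%: we call it the reagent budget. We take over-reaction product to be target that took a second reagent, so each substrate turned spends one reagent and each over-reaction product one more. The budget then equals substrate turned plus over-reaction product plus reagent still there. With equal charges, over-reaction product equals substrate left minus reagent left.

Midnight stalled: its over-reaction product went from 14.5% to 16.6% between 15.0 min and 25.0 min. The noon readings at 25.0 min leave about 30.6% of its budget unread by target plus twice over-reaction product, a figure that carries their scatter. Our bench rule gives delta that same unread part, so its tally reaches about 69.4%. Noon passed this tally roughly midway between 5.00 min and 10.0 min, so we reckon about 21.6% for delta.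

That rule borrows noon's reagent per substrate, 140%, and it stops where a flask leaves the range of the runs. Zeta's first portion meets 300%, more than dusk's 219%, and dusk is the richest run. At 25.0 min dusk read 36.5% over-reaction product against 16.5% target. So we put zeta and theta above delta, unranked, and beta and alpha below it, since their hot stretch of 10.0 min is shorter than the 15.0 min midnight took to stall.

The forecast named delta, where “the reagent budget stops at about 50% conversion”, with 24% there, 16% for theta, 17% for zeta, 18% for beta and 19% for alpha. It differs from ours by placing the fed flasks below delta.

The flasks gave 25.7% in zeta, 23.5% in theta, 18.7% in delta, 15.3% in alpha and 15.1% in beta, so zeta stands highest.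

    substrate + reagent → open intermediate (k = 0.0200 M⁻¹ s⁻¹, Ea = 82.0 kJ mol⁻¹)
    open intermediate → target (k = 0.00450 s⁻¹, Ea = 115 kJ mol⁻¹)
    reagent + target → over-reaction product (k = 0.0140 M⁻¹ s⁻¹, Ea = 92.0 kJ mol⁻¹)
    open intermediate + capture agent → trapped intermediate (k = 0.00560 M⁻¹ s⁻¹, Ea = 92.0 kJ mol⁻¹)
    (constants at 100 °C)

In delta, reagent, the limiting reagent there, fell to 0.225% of its charge by 25.0 min, and the budget of 100% closed as 81.1% substrate turned plus 18.7% over-reaction product. In zeta, target met reagent from the first portion on, and the same budget closed as 72.1% substrate turned, 25.7% over-reaction product and 2.22% reagent, with 27.9% of the substrate left at 25.0 min.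

The numbers in the tables were computed for an exercise.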